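The 14‑membered ring is disconnected at the bond between the acetoxy‑bearing ring carbon (the CH–OAc next to the butenolide CH2) and the adjacent methyl‑bearing olefinic carbon. This allylic carbinol / E‑trisubstituted alkene pair is the retron of a nickel‑catalysed reductive alkyne–aldehyde coupling. In one operation the key step closes the macrocycle, forms the C–C bond, fixes the E‑C(CH3)=CH geometry by syn delivery of H and carbon, and creates the carbinol stereocentre. Its precursor is an acyclic ynal: an (S)‑butenolide carrying a CH2CHO arm, linked through the geraniol‑derived E‑alkene and a Z‑enoate to a methyl‑capped alkyne.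

Key step: step 10

Remark: the (R,R)‑ProPhenol ligand is assumed to direct the alkynylide to the Re face of enal 9; if the sense proves opposite, the (S,S)‑ligand is used with no other change.

Step 1
Reactants: 1 pent‑3‑yn‑1‑ol
Product: 2 5‑iodopent‑2‑yne
Conditions: I2, PPh3, imidazole, CH2Cl2, 0 °C → rt
Reagents that add atoms: iodine, II
Why: Appel‑type iodination should replace the primary hydroxyl by iodide through SN2 displacement of the oxyphosphonium group, the internal alkyne being inert.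

Step 2
Reactants: 2 5‑iodopent‑2‑yne; 3 methyl 2‑[bis(2,2,2‑trifluoroethoxy)phosphoryl]acetate
Product: 4 methyl 2‑[bis(2,2,2‑trifluoroethoxy)phosphoryl]hept‑5‑ynoate (racemic; the centre is lost in step 4)
Conditions: NaH, DMF, 0 °C → rt (3 in slight excess)
Reagents that add atoms: none
Why: C‑alkylation of the stabilised, weakly basic sodium phosphonoacetate with the primary iodide (SN2) should outrun elimination and give the α‑substituted olefination reagent.

Step 3
Reactants: 5 geranyl acetate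
Product: 6 (2E)‑3‑methyl‑6‑oxohex‑2‑en‑1‑yl acetate
Conditions: O3 (1 equiv), CH2Cl2/MeOH, −78 °C; then Me2S, −78 °C → rt
Reagents that add atoms: ozone, O=[O+][O-]
Why: Chemoselective ozonolysis should cleave the electron‑rich distal alkene before the one deactivated by the allylic acetate, and reductive work‑up gives the aldehyde with the E‑alkene intact.

Step 4
Reactants: 4 methyl 2‑[bis(2,2,2‑trifluoroethoxy)phosphoryl]hept‑5‑ynoate; 6 (2E)‑3‑methyl‑6‑oxohex‑2‑en‑1‑yl acetate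
Product: 7 methyl (2Z,6E)‑8‑(acetyloxy)‑6‑methyl‑2‑(pent‑3‑yn‑1‑yl)octa‑2,6‑dienoate
Conditions: 4, KHMDS, 18‑crown‑6, THF, −78 °C; then 6, −78 °C
Reagents that add atoms: none
Why: Still–Gennari olefination, in which the electron‑poor phosphonate eliminates faster than the adducts equilibrate, should give the kinetic Z‑enoate with CO2Me cis to the chain.

Step 5
Reactants: 7 methyl (2Z,6E)‑8‑(acetyloxy)‑6‑methyl‑2‑(pent‑3‑yn‑1‑yl)octa‑2,6‑dienoate
Product: 8 methyl (2Z,6E)‑8‑hydroxy‑6‑methyl‑2‑(pent‑3‑yn‑1‑yl)octa‑2,6‑dienoate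
Conditions: K2CO3, MeOH, 0 °C → rt
Reagents that add atoms: none
Why: Zemplén‑type transesterification should remove the primary allylic acetate, while exchange at the methyl ester is degenerate in methanol and the enoate geometry is untouched.

Step 6
Reactants: 8 methyl (2Z,6E)‑8‑hydroxy‑6‑methyl‑2‑(pent‑3‑yn‑1‑yl)octa‑2,6‑dienoate
Product: 9 methyl (2Z,6E)‑6‑methyl‑8‑oxo‑2‑(pent‑3‑yn‑1‑yl)octa‑2,6‑dienoate
Conditions: MnO2, CH2Cl2, rt
Reagents that add atoms: none
Why: MnO2 oxidises allylic alcohols selectively and should give the E‑enal without isomerisation or over‑oxidation.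

Step 7
Reactants: 9 methyl (2Z,6E)‑6‑methyl‑8‑oxo‑2‑(pent‑3‑yn‑1‑yl)octa‑2,6‑dienoate; 10 methyl propiolate
Product: 11 dimethyl (4S,5E,9Z)‑4‑hydroxy‑6‑methyl‑10‑(pent‑3‑yn‑1‑yl)undeca‑5,9‑dien‑2‑ynedioate
Conditions: Me2Zn (3 equiv), (R,R)‑ProPhenol (20 mol%), Ph3P=O (40 mol%), toluene, 4 °C; aq NH4Cl
Reagents that add atoms: none
Why: Catalytic asymmetric alkynylation with the dinuclear zinc–ProPhenol catalyst should add the zinc alkynylide of methyl propiolate 1,2 to the Re face of the enal, setting the (S)‑carbinol that becomes the C–O stereocentre of the butenolide.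

Step 8
Reactants: 11 dimethyl (4S,5E,9Z)‑4‑hydroxy‑6‑methyl‑10‑(pent‑3‑yn‑1‑yl)undeca‑5,9‑dien‑2‑ynedioate; 12 (1,3‑dioxolan‑2‑ylmethyl)magnesium bromide
Product: 13 methyl (2Z,6E)‑7‑[(2S)‑3‑(1,3‑dioxolan‑2‑ylmethyl)‑4‑methyl‑5‑oxo‑2,5‑dihydrofuran‑2‑yl]‑6‑methyl‑2‑(pent‑3‑yn‑1‑yl)hepta‑2,6‑dienoate
Conditions: 12 (2.5 equiv), CuBr·SMe2 (1.25 equiv), THF, −78 → −40 °C; 11, −78 °C; then MeI, HMPA, −78 → −20 °C; aq NH4Cl
Reagents that add atoms: iodomethane, CI
Why: Tandem syn‑carbocupration of the ynoate, lactonisation and C‑alkylation should place the acetal arm on the β‑carbon with the γ‑alkoxide cis to the ester so that the butenolide closes, the α‑cuprio carbon then being methylated by MeI, and the carbinol centre is not touched.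

Step 9
Reactants: 13 methyl (2Z,6E)‑7‑[(2S)‑3‑(1,3‑dioxolan‑2‑ylmethyl)‑4‑methyl‑5‑oxo‑2,5‑dihydrofuran‑2‑yl]‑6‑methyl‑2‑(pent‑3‑yn‑1‑yl)hepta‑2,6‑dienoate
Product: 14 methyl (2Z,6E)‑6‑methyl‑7‑[(2S)‑4‑methyl‑5‑oxo‑3‑(2‑oxoethyl)‑2,5‑dihydrofuran‑2‑yl]‑2‑(pent‑3‑yn‑1‑yl)hepta‑2,6‑dienoate
Conditions: 1 M aq HCl, THF, 0 °C → rt; crude product used at once
Reagents that add atoms: water, O
Why: Acid hydrolysis of the 1,3‑dioxolane should unmask the aldehyde, and low temperature with short contact should keep the double bond inside the butenolide.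

Step 10
Reactants: 14 methyl (2Z,6E)‑6‑methyl‑7‑[(2S)‑4‑methyl‑5‑oxo‑3‑(2‑oxoethyl)‑2,5‑dihydrofuran‑2‑yl]‑2‑(pent‑3‑yn‑1‑yl)hepta‑2,6‑dienoate
Product: 16 methyl (5S,6E,10Z,14E,15aS)‑5‑hydroxy‑3,6,14‑trimethyl‑2‑oxo‑2,4,5,8,9,12,13,15a‑octahydrocyclotetradeca[b]furan‑10‑carboxylate, via macrocyclic triethylsilyl ether 15 (not isolated)
Conditions: Ni(cod)2 (25 mol%), IMes (free carbene, 25 mol%), Et3SiH (5 equiv), THF, rt, syringe‑pump addition of 14 (final 0.005 M); then HF·pyridine, 0 °C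
Reagents that add atoms: none
Why: Ni(0)–IMes binds the alkyne and the aldehyde of 14, and oxidative cyclisation joins the aldehyde carbon to the methyl‑bearing alkyne carbon in a five‑membered oxanickelacycle; σ‑bond metathesis with Et3SiH and C–H reductive elimination then deliver H cis to the new C–C bond and release silyl ether 15, which HF·pyridine cleaves to 16. The closest known reaction type is the Ni/NHC‑catalysed reductive macrocyclisation of ynals with silanes (aldehyde–alkyne reductive coupling), in which small carbene ligands direct methyl‑capped alkynes to endocyclic E‑trisubstituted allylic silyl ethers. The 14‑membered carbocycle closes in the endocyclic mode (both alkyne carbons in the ring), which should be favoured over the 13‑membered exocyclic ethylidene alternative by the small IMes ligand, which places the larger alkyne substituent next to nickel, and by slow addition at high dilution. The new (S)‑carbinol centre is to be set under substrate control: the (S)‑configured C–O carbon of the rigid, planar butenolide, two atoms from the aldehyde carbon, restricts which carbonyl face the tethered alkyne can reach in the macrocyclic transition state; the sense of this bias cannot be assigned with certainty in advance, and a minor epimer would be separated at 16. The E geometry follows from syn addition of H and carbon across the alkyne. The step needs chemoselectivity for the alkyne/aldehyde pair, which should be secured because the α,β‑disubstituted enoate and the tetrasubstituted butenolide are poor π‑ligands for Ni(0), and the base‑free carbene complex spares the enolisable CH2CHO arm.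

Step 11
Reactants: 16 methyl (5S,6E,10Z,14E,15aS)‑5‑hydroxy‑3,6,14‑trimethyl‑2‑oxo‑2,4,5,8,9,12,13,15a‑octahydrocyclotetradeca[b]furan‑10‑carboxylate
Product: 17 16‑oxosarcoglaucol acetate, methyl (5S,6E,10Z,14E,15aS)‑5‑(acetyloxy)‑3,6,14‑trimethyl‑2‑oxo‑2,4,5,8,9,12,13,15a‑octahydrocyclotetradeca[b]furan‑10‑carboxylate
Conditions: Ac2O, pyridine, DMAP (cat.), CH2Cl2, 0 °C
Reagents that add atoms: acetic anhydride, CC(=O)OC(C)=O
Why: DMAP‑catalysed O‑acylation should acetylate the secondary allylic alcohol with retention at carbon, the mild base and low temperature avoiding epimerisation of the butenolide γ‑centre.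

Compound list
1 | pent‑3‑yn‑1‑ol | CC#CCCO | starting material
2 | 5‑iodopent‑2‑yne | CC#CCCI | intermediate
3 | methyl 2‑[bis(2,2,2‑trifluoroethoxy)phosphoryl]acetate | COC(=O)CP(=O)(OCC(F)(F)F)OCC(F)(F)F | starting material
4 | methyl 2‑[bis(2,2,2‑trifluoroethoxy)phosphoryl]hept‑5‑ynoate (racemic) | COC(=O)C(CCC#CC)P(=O)(OCC(F)(F)F)OCC(F)(F)F | intermediate
5 | geranyl acetate, (2E)‑3,7‑dimethylocta‑2,6‑dien‑1‑yl acetate | CC(C)=CCC/C(C)=C/COC(C)=O | starting material
6 | (2E)‑3‑methyl‑6‑oxohex‑2‑en‑1‑yl acetate | O=CCC/C(C)=C/COC(C)=O | intermediate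
7 | methyl (2Z,6E)‑8‑(acetyloxy)‑6‑methyl‑2‑(pent‑3‑yn‑1‑yl)octa‑2,6‑dienoate | COC(=O)/C(CCC#CC)=C\CC/C(C)=C/COC(C)=O | intermediate
8 | methyl (2Z,6E)‑8‑hydroxy‑6‑methyl‑2‑(pent‑3‑yn‑1‑yl)octa‑2,6‑dienoate | COC(=O)/C(CCC#CC)=C\CC/C(C)=C/CO | intermediate
9 | methyl (2Z,6E)‑6‑methyl‑8‑oxo‑2‑(pent‑3‑yn‑1‑yl)octa‑2,6‑dienoate | COC(=O)/C(CCC#CC)=C\CC/C(C)=C/C=O | intermediate
10 | methyl propiolate | C#CC(=O)OC | starting material
11 | dimethyl (4S,5E,9Z)‑4‑hydroxy‑6‑methyl‑10‑(pent‑3‑yn‑1‑yl)undeca‑5,9‑dien‑2‑ynedioate | COC(=O)/C(CCC#CC)=C\CC/C(C)=C/[C@H](O)C#CC(=O)OC | intermediate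
12 | (1,3‑dioxolan‑2‑ylmethyl)magnesium bromide | Br[Mg]CC1OCCO1 | starting material
13 | methyl (2Z,6E)‑7‑[(2S)‑3‑(1,3‑dioxolan‑2‑ylmethyl)‑4‑methyl‑5‑oxo‑2,5‑dihydrofuran‑2‑yl]‑6‑methyl‑2‑(pent‑3‑yn‑1‑yl)hepta‑2,6‑dienoate | COC(=O)/C(CCC#CC)=C\CC/C(C)=C/[C@@H]1OC(=O)C(C)=C1CC1OCCO1 | intermediate
14 | methyl (2Z,6E)‑6‑methyl‑7‑[(2S)‑4‑methyl‑5‑oxo‑3‑(2‑oxoethyl)‑2,5‑dihydrofuran‑2‑yl]‑2‑(pent‑3‑yn‑1‑yl)hepta‑2,6‑dienoate | COC(=O)/C(CCC#CC)=C\CC/C(C)=C/[C@@H]1OC(=O)C(C)=C1CC=O | intermediate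
15 | methyl (5S,6E,10Z,14E,15aS)‑3,6,14‑trimethyl‑2‑oxo‑5‑[(triethylsilyl)oxy]‑2,4,5,8,9,12,13,15a‑octahydrocyclotetradeca[b]furan‑10‑carboxylate | COC(=O)/C1=C\CC/C(C)=C/[C@@H]2OC(=O)C(C)=C2C[C@H](O[Si](CC)(CC)CC)/C(C)=C/CC1 | intermediate
16 | methyl (5S,6E,10Z,14E,15aS)‑5‑hydroxy‑3,6,14‑trimethyl‑2‑oxo‑2,4,5,8,9,12,13,15a‑octahydrocyclotetradeca[b]furan‑10‑carboxylate | COC(=O)/C1=C\CC/C(C)=C/[C@@H]2OC(=O)C(C)=C2C[C@H](O)/C(C)=C/CC1 | intermediate
17 | 16‑oxosarcoglaucol acetate | COC(=O)/C1=C\CC/C(C)=C/[C@@H]2OC(=O)C(C)=C2C[C@H](OC(C)=O)/C(C)=C/CC1 | target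

Total step count: 11. Longest linear sequence: 10 steps (from 1 through steps 1, 2 and 4–11; the branch from geranyl acetate 5 is 9 steps).

Steps most likely to fail

Step 10. The oxidative cyclisation may take the exocyclic course, forming the bond at the chain‑bearing alkyne carbon and a 13‑membered ring. Nickel(0) may also insert into the allylic C–O bond of the γ‑alkenyl lactone, the aldehyde may enolise on the catalyst, or discrimination between the two carbonyl faces may be poor. The fallback replaces the reductive coupling by a Nozaki–Hiyama–Kishi macrocyclisation and sets out from 13. Hydrozirconation of the methyl alkyne with Cp2Zr(H)Cl (THF, rt; a small excess lets the alkenylzirconium isomers equilibrate toward zirconium on the methyl‑bearing carbon), followed by iodinolysis with I2 in the same flask, should give the (E)‑vinyl iodide methyl (2Z,6E)‑7‑[(2S)‑3‑(1,3‑dioxolan‑2‑ylmethyl)‑4‑methyl‑5‑oxo‑2,5‑dihydrofuran‑2‑yl]‑2‑[(3E)‑4‑iodopent‑3‑en‑1‑yl]‑6‑methylhepta‑2,6‑dienoate F1. Hydrolysis of the dioxolane as in step 9 should give the iodo aldehyde methyl (2Z,6E)‑2‑[(3E)‑4‑iodopent‑3‑en‑1‑yl]‑6‑methyl‑7‑[(2S)‑4‑methyl‑5‑oxo‑3‑(2‑oxoethyl)‑2,5‑dihydrofuran‑2‑yl]hepta‑2,6‑dienoate F2. Treatment with CrCl2 and catalytic NiCl2 in DMSO/THF at high dilution, with a chiral sulfonamide ligand on chromium for reagent control of the carbonyl face, closes the same bond under neutral conditions and comes back to the route at 16.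

Step 8. The α‑cuprio enoate may be protonated instead of methylated, or may lose its geometry through the allenoate before the lactone closes, so that the open‑chain hydroxy ester cannot cyclise. The fallback sets out from 11 and introduces the methyl group by cross‑coupling instead of alkylation. The same carbocupration with the cuprate from 12 is quenched with iodine, which traps alkenylcopper species at −78 °C, to give the α‑iodobutenolide methyl (2Z,6E)‑7‑[(2S)‑3‑(1,3‑dioxolan‑2‑ylmethyl)‑4‑iodo‑5‑oxo‑2,5‑dihydrofuran‑2‑yl]‑6‑methyl‑2‑(pent‑3‑yn‑1‑yl)hepta‑2,6‑dienoate F3. Stille coupling with Me4Sn (Pd2(dba)3, AsPh3, CuI, NMP, rt) then comes back to the route at 13.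

Step 9. Acid‑catalysed enolisation of the doubly activated CH2 between the aldehyde and the butenolide may move the ring double bond into conjugation with the aldehyde, or the oxocarbenium ion may eliminate to a dienyl ether instead of being hydrolysed. The fallback sets out from 11 and generates the aldehyde by oxidation under non‑acidic conditions. Carbocupration with lithium divinylcuprate and trapping with MeI/HMPA as in step 8 should give the vinylbutenolide methyl (2Z,6E)‑7‑[(2S)‑3‑ethenyl‑4‑methyl‑5‑oxo‑2,5‑dihydrofuran‑2‑yl]‑6‑methyl‑2‑(pent‑3‑yn‑1‑yl)hepta‑2,6‑dienoate F4. Hydroboration of the terminal vinyl group with 9‑BBN (THF, 0 °C; NaBO3·4H2O work‑up) should give the primary alcohol methyl (2Z,6E)‑7‑[(2S)‑3‑(2‑hydroxyethyl)‑4‑methyl‑5‑oxo‑2,5‑dihydrofuran‑2‑yl]‑6‑methyl‑2‑(pent‑3‑yn‑1‑yl)hepta‑2,6‑dienoate F5. Dess–Martin oxidation buffered with NaHCO3 then comes back to the route at 14.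

Further compounds
F1 | step 10 | methyl (2Z,6E)‑7‑[(2S)‑3‑(1,3‑dioxolan‑2‑ylmethyl)‑4‑methyl‑5‑oxo‑2,5‑dihydrofuran‑2‑yl]‑2‑[(3E)‑4‑iodopent‑3‑en‑1‑yl]‑6‑methylhepta‑2,6‑dienoate | COC(=O)/C(CC/C=C(\C)I)=C\CC/C(C)=C/[C@@H]1OC(=O)C(C)=C1CC1OCCO1
F2 | step 10 | methyl (2Z,6E)‑2‑[(3E)‑4‑iodopent‑3‑en‑1‑yl]‑6‑methyl‑7‑[(2S)‑4‑methyl‑5‑oxo‑3‑(2‑oxoethyl)‑2,5‑dihydrofuran‑2‑yl]hepta‑2,6‑dienoate | COC(=O)/C(CC/C=C(\C)I)=C\CC/C(C)=C/[C@@H]1OC(=O)C(C)=C1CC=O
F3 | step 8 | methyl (2Z,6E)‑7‑[(2S)‑3‑(1,3‑dioxolan‑2‑ylmethyl)‑4‑iodo‑5‑oxo‑2,5‑dihydrofuran‑2‑yl]‑6‑methyl‑2‑(pent‑3‑yn‑1‑yl)hepta‑2,6‑dienoate | COC(=O)/C(CCC#CC)=C\CC/C(C)=C/[C@@H]1OC(=O)C(I)=C1CC1OCCO1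
F4 | step 9 | methyl (2Z,6E)‑7‑[(2S)‑3‑ethenyl‑4‑methyl‑5‑oxo‑2,5‑dihydrofuran‑2‑yl]‑6‑methyl‑2‑(pent‑3‑yn‑1‑yl)hepta‑2,6‑dienoate | COC(=O)/C(CCC#CC)=C\CC/C(C)=C/[C@@H]1OC(=O)C(C)=C1C=C
F5 | step 9 | methyl (2Z,6E)‑7‑[(2S)‑3‑(2‑hydroxyethyl)‑4‑methyl‑5‑oxo‑2,5‑dihydrofuran‑2‑yl]‑6‑methyl‑2‑(pent‑3‑yn‑1‑yl)hepta‑2,6‑dienoate | COC(=O)/C(CCC#CC)=C\CC/C(C)=C/[C@@H]1OC(=O)C(C)=C1CCO
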